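**Retrosynthetic overview**
- The target is the C2-symmetric 3,3'-dimer of (2R)-liquiritigenin. C4–C3–C3'–C4' is a 1,4-diketone, so the last C–C bond made is C3–C3', by silicon-tethered oxidative coupling of two identical (2R)-flavanone enol ethers, each new centre anti to its C2 aryl group.
- Each pyranone ring is cut at O1–C8a and C3–C4 and is made in one operation from an (R)-β-hydroxy ester dianion (O1–C2–C3 as 1,3-O,C-dinucleophile) and a 2-fluoro-4-(benzyloxy)benzoate (C4–C4a–C8a as 1,3-dielectrophile).
- Enabling feature: on ring A the ketone carbon C4 sits on C4a, ortho to the ether carbon C8a, and O1–C2–C3 is an aldol-type array. Acylating C3 with the ring A ester therefore creates the very ortho-carbonyl that activates C8a–F for displacement by O1; a tert-butyl ester on C3 (later lost as isobutene and CO2) supplies the carbanion and blocks retro-aldol cleavage.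
- Only C2 is set by a catalyst (asymmetric transfer hydrogenation of a β-keto ester); C3 and C3' follow from it under substrate control.
- Ring order: rings A and B are bought as benzenes, the two pyranone rings are closed in the key step, then the halves are joined; the four phenols travel as benzyl ethers and are freed last.

Key step: step 4

Assumption: the (R,R)-TsDPEN ruthenium catalyst is taken to give the R carbinol, as it does for simple aryl alkyl ketones (the CIP order O > aryl > CH2 is the same here); the antipodal ligand would be used if the sense proved opposite.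

**Step 1**
Reactants: 1 methyl 4-(benzyloxy)benzoate; 2 tert-butyl acetate
Product: 4 tert-butyl 3-[4-(benzyloxy)phenyl]-3-oxopropanoate, via lithium enolate of tert-butyl acetate 3 (not isolated)
Conditions: LiN(iPr)2, THF, −78 °C; then 1, −78 → 0 °C; aq HCl
Reagents that add atoms: none
Why: Crossed Claisen condensation of an ester enolate with a non-enolisable aryl ester, driven by deprotonation of the β-keto ester product; no stereocentre is formed.

**Step 2**
Reactants: 4 tert-butyl 3-[4-(benzyloxy)phenyl]-3-oxopropanoate
Product: 5 tert-butyl (3R)-3-[4-(benzyloxy)phenyl]-3-hydroxypropanoate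
Conditions: RuCl(p-cymene)[(R,R)-TsDPEN] (1 mol %), HCO2H/Et3N (5:2), DMF, 40 °C
Reagents that add atoms: none
Why: Noyori asymmetric transfer hydrogenation of an aryl ketone, in which the ruthenium hydride and the ligand N–H deliver H2 through a six-membered transition state organised by the aryl group, so that the (R,R) ligand should set the carbinol carbon (the future C2) as R.

**Step 3**
Reactants: 6 methyl 2-fluoro-4-hydroxybenzoate; 7 benzyl bromide
Product: 8 methyl 4-(benzyloxy)-2-fluorobenzoate
Conditions: K2CO3, DMF, 23 °C
Reagents that add atoms: none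
Why: Williamson etherification (SN2 of the phenoxide on benzyl bromide), mild enough to leave the ester and the aryl fluoride untouched.

**Step 4**
Reactants: 5 tert-butyl (3R)-3-[4-(benzyloxy)phenyl]-3-hydroxypropanoate; 8 methyl 4-(benzyloxy)-2-fluorobenzoate
Product: 11 tert-butyl (2R,3S)-7-(benzyloxy)-2-[4-(benzyloxy)phenyl]-4-oxochromane-3-carboxylate, via dilithium alkoxide enolate of the hydroxy ester 9 (not isolated), via open-chain C-acylated dilithium salt 10 (not isolated)
Conditions: LiN(iPr)2 (2.1 equiv), THF, −78 → −20 °C; 8, −78 → 0 °C; DMPU, 0 → 25 °C; AcOH, −20 °C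
Reagents that add atoms: none
Why: Proposed new method: LiN(iPr)2 converts 5 into its chelated dilithium alkoxide–enolate 9 (the Fráter–Seebach dianion, whose oxido group cannot leave), the enolate carbon C3 attacks the non-enolisable ester 8 in a Claisen-type acylation, the expelled methoxide deprotonates the new β-keto ester to give 10 (an enolate that can no longer undergo retro-aldol cleavage), and the C2 alkoxide then adds to C8a, now ortho to the C4 carbonyl, with loss of fluoride (SNAr through a Meisenheimer adduct). The closest known reaction types are the acylation of ester and β-keto ester dianions by esters and the Grohe–Heitzer cycloaracylation (C-acylation by a 2-halobenzoyl donor followed by SNAr closure of a heteroatom onto the arene), which is established for enamino esters and 1,3-dicarbonyl enolates but not for a β-hydroxy ester dianion with an sp3 alkoxide as the ring-closing nucleophile. The pyranone ring closes by 6-exo-trig attack of O1 on the aromatic carbon C8a. C2 takes part in no bond-forming event and keeps the R configuration of 5, whereas C3 is epimerisable, should settle trans to the aryl group (3S) and is erased in step 5. The step needs C- over O-acylation (alkoxide transesterification is slow and reversible while enolate acylation is made irreversible by deprotonation), closure by the localised alkoxide and not by the delocalised enolate oxygen, and retention at C2 (lithium counter-ion, low temperature and an acidic quench before the product enolate can open by retro-oxa-Michael reaction).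

**Step 5**
Reactants: 11 tert-butyl (2R,3S)-7-(benzyloxy)-2-[4-(benzyloxy)phenyl]-4-oxochromane-3-carboxylate
Product: 13 (2R)-7-(benzyloxy)-2-[4-(benzyloxy)phenyl]chroman-4-one, via β-keto acid 12 (not isolated)
Conditions: TsOH·H2O (0.2 equiv), toluene, 80 °C
Reagents that add atoms: none
Why: Acid-promoted E1 loss of isobutene from the tert-butyl ester and decarboxylation of the β-keto acid through its cyclic transition state, a sequence closely precedented for 3-carboxylated flavanones, which leaves C2 untouched and turns C3 into CH2.

**Step 6**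
Reactants: 13 (2R)-7-(benzyloxy)-2-[4-(benzyloxy)phenyl]chroman-4-one (two equivalents)
Product: 15 bis{[(2R)-7-(benzyloxy)-2-[4-(benzyloxy)phenyl]-2H-chromen-4-yl]oxy}di(propan-2-yl)silane, via mono-enol silyl triflate 14 (not isolated)
Conditions: iPr2Si(OTf)2 (0.5 equiv), Et3N, CH2Cl2, 0 → 23 °C
Reagents that add atoms: diisopropylsilyl bis(trifluoromethanesulfonate), CC(C)[Si](OS(=O)(=O)C(F)(F)F)(OS(=O)(=O)C(F)(F)F)C(C)C
Why: Twofold soft enolisation (silyl triflate with a tertiary amine) at one silicon gives the symmetrical silyl bis-enol ether without a free enolate, so the retro-oxa-Michael ring opening that would erode C2 is avoided.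

**Step 7**
Reactants: 15 bis{[(2R)-7-(benzyloxy)-2-[4-(benzyloxy)phenyl]-2H-chromen-4-yl]oxy}di(propan-2-yl)silane
Product: 16 (2R,2'R,3S,3'S)-7,7'-bis(benzyloxy)-2,2'-bis[4-(benzyloxy)phenyl]-[3,3'-bichromane]-4,4'-dione
Conditions: (NH4)2Ce(NO3)6 (2.2 equiv), NaHCO3, MeCN, −10 °C
Reagents that add atoms: none
Why: Silicon-tethered oxidative coupling of a bis-enol ether (one-electron oxidation, intramolecular attack of the radical cation on the second enol ether, second oxidation and desilylation) should give the 1,4-diketone, with each C3 attacked on the face anti to its pseudo-equatorial C2 aryl group (2,3-trans, 3S and 3'S), and because both halves are 2R the trans,trans product can only be the C2-symmetric isomer.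

**Step 8**
Reactants: 16 (2R,2'R,3S,3'S)-7,7'-bis(benzyloxy)-2,2'-bis[4-(benzyloxy)phenyl]-[3,3'-bichromane]-4,4'-dione
Product: 17 (2R,2'R,3S,3'S)-7,7'-dihydroxy-2,2'-bis(4-hydroxyphenyl)-[3,3'-bichromane]-4,4'-dione
Conditions: H2 (1 atm), 10% Pd/C, EtOAc/MeOH, 23 °C
Reagents that add atoms: none
Why: Hydrogenolysis of the four aryl benzyl ethers under neutral conditions neither enolises C3 nor opens the pyranone rings, so all four stereocentres should be retained.

**Compound list**
1 | methyl 4-(benzyloxy)benzoate | COC(=O)c1ccc(OCc2ccccc2)cc1 | starting material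
2 | tert-butyl acetate | CC(=O)OC(C)(C)C | starting material
3 | lithium enolate of tert-butyl acetate (not isolated) | [Li+].C=C([O-])OC(C)(C)C | intermediate
4 | tert-butyl 3-[4-(benzyloxy)phenyl]-3-oxopropanoate | CC(C)(C)OC(=O)CC(=O)c1ccc(OCc2ccccc2)cc1 | intermediate
5 | tert-butyl (3R)-3-[4-(benzyloxy)phenyl]-3-hydroxypropanoate | CC(C)(C)OC(=O)C[C@@H](O)c1ccc(OCc2ccccc2)cc1 | intermediate
6 | methyl 2-fluoro-4-hydroxybenzoate | COC(=O)c1ccc(O)cc1F | starting material
7 | benzyl bromide | BrCc1ccccc1 | starting material
8 | methyl 4-(benzyloxy)-2-fluorobenzoate | COC(=O)c1ccc(OCc2ccccc2)cc1F | intermediate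
9 | dilithium alkoxide enolate of 5 (not isolated; carbinol configuration as in 5) | [Li+].[Li+].[O-][C@H](C=C([O-])OC(C)(C)C)c1ccc(OCc2ccccc2)cc1 | intermediate
10 | open-chain C-acylated dilithium salt: alkoxide and β-keto ester enolate of tert-butyl 2-[4-(benzyloxy)-2-fluorobenzoyl]-3-[4-(benzyloxy)phenyl]-3-hydroxypropanoate (not isolated; carbinol configuration as in 5) | [Li+].[Li+].[O-][C@@H](c1ccc(OCc2ccccc2)cc1)C(C(=O)OC(C)(C)C)=C([O-])c1ccc(OCc2ccccc2)cc1F | intermediate
11 | tert-butyl (2R,3S)-7-(benzyloxy)-2-[4-(benzyloxy)phenyl]-4-oxochromane-3-carboxylate | O=C1c2ccc(OCc3ccccc3)cc2O[C@@H](c2ccc(OCc3ccccc3)cc2)[C@@H]1C(=O)OC(C)(C)C | intermediate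
12 | (2R,3S)-7-(benzyloxy)-2-[4-(benzyloxy)phenyl]-4-oxochromane-3-carboxylic acid (not isolated) | O=C1c2ccc(OCc3ccccc3)cc2O[C@@H](c2ccc(OCc3ccccc3)cc2)[C@@H]1C(=O)O | intermediate
13 | (2R)-7-(benzyloxy)-2-[4-(benzyloxy)phenyl]chroman-4-one | O=C1c2ccc(OCc3ccccc3)cc2O[C@@H](c2ccc(OCc3ccccc3)cc2)C1 | intermediate
14 | {[(2R)-7-(benzyloxy)-2-[4-(benzyloxy)phenyl]-2H-chromen-4-yl]oxy}di(propan-2-yl)silyl trifluoromethanesulfonate (not isolated) | CC(C)[Si](OC1=C[C@H](c2ccc(OCc3ccccc3)cc2)Oc2cc(OCc3ccccc3)ccc12)(OS(=O)(=O)C(F)(F)F)C(C)C | intermediate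
15 | bis{[(2R)-7-(benzyloxy)-2-[4-(benzyloxy)phenyl]-2H-chromen-4-yl]oxy}di(propan-2-yl)silane | CC(C)[Si](OC1=C[C@H](c2ccc(OCc3ccccc3)cc2)Oc2cc(OCc3ccccc3)ccc12)(OC1=C[C@H](c2ccc(OCc3ccccc3)cc2)Oc2cc(OCc3ccccc3)ccc12)C(C)C | intermediate
16 | (2R,2'R,3S,3'S)-7,7'-bis(benzyloxy)-2,2'-bis[4-(benzyloxy)phenyl]-[3,3'-bichromane]-4,4'-dione | O=C1c2ccc(OCc3ccccc3)cc2O[C@@H](c2ccc(OCc3ccccc3)cc2)[C@@H]1[C@@H]1C(=O)c2ccc(OCc3ccccc3)cc2O[C@H]1c1ccc(OCc2ccccc2)cc1 | intermediate
17 | (2R,2'R,3S,3'S)-7,7'-dihydroxy-2,2'-bis(4-hydroxyphenyl)-[3,3'-bichromane]-4,4'-dione | O=C1c2ccc(O)cc2O[C@@H](c2ccc(O)cc2)[C@@H]1[C@@H]1C(=O)c2ccc(O)cc2O[C@H]1c1ccc(O)cc1 | target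

**Totals and risks**
Total step count: 8. Longest linear sequence: 7 steps (steps 1, 2, 4, 5, 6, 7, 8).

The three steps most likely to fail:

Step 4 (Proposed new method). The benzylic alkoxide of the dianion may be transesterified by 8 and the resulting β-aroyloxy enolate may eliminate to the cinnamate. Fluoride displacement may be slow because the activating carbonyl is tied up in the enolate. The C2 configuration may erode through reversible retro-oxa-Michael opening of the product enolate. The fallback uses known chemistry and sets out from benzyl bromide 7. Purchased 7-hydroxy-4H-chromen-4-one is O-benzylated (K2CO3, DMF) to 7-(benzyloxy)-4H-chromen-4-one F1. Palladium-catalysed asymmetric conjugate addition of purchased 4-(benzyloxy)phenylboronic acid to F1 follows (Pd(OCOCF3)2, the tert-butyl pyridine-oxazoline ligand enantiomer that gives the 2R product, NH4PF6, H2O, 1,2-dichloroethane, 60 °C). It comes back to the route at 13, so that steps 1, 2, 4 and 5 are bypassed.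

Step 7. The enol ether radical cation may lose the activated C2 hydrogen and aromatise to the flavone instead of coupling. The benzyloxyarenes may be oxidised. The bis-enol ether may hydrolyse before it is oxidised. The fallback sets out from 13 and gives up the silicon tether. Kinetic deprotonation (LiN(iPr)2, THF, −78 °C) gives the lithium enolate of 13 F2, which is coupled intermolecularly with anhydrous CuCl2 in DMF (−78 → −40 °C). It comes back to the route at 16.

Step 8. Once the benzyl ethers are gone, the doubly activated benzylic C2–O1 bonds may be cleaved hydrogenolytically, or the aryl ketones reduced. The fallback sets out from 16 and removes the benzyl groups without a reductant: BCl3 with pentamethylbenzene as cation scavenger in CH2Cl2 at −78 °C. It comes back to the route at 17 and passes through no new compound.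

**Further compounds**
F1 | step 4 | 7-(benzyloxy)-4H-chromen-4-one | O=c1ccoc2cc(OCc3ccccc3)ccc12
F2 | step 7 | lithium enolate of (2R)-7-(benzyloxy)-2-[4-(benzyloxy)phenyl]chroman-4-one | [Li+].[O-]C1=C[C@H](c2ccc(OCc3ccccc3)cc2)Oc2cc(OCc3ccccc3)ccc12
F0 | step 8 | none | none
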